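## Retrosynthetic overview

1. The target comes from desilylation of its C12 silyl ether. That ether comes from a (−)-MIB-catalysed isopropenylzinc addition to a macrocyclic aldehyde, which sets C3'.
2. The 11-membered carbocycle is the last ring formed. It is closed by ring-closing metathesis at C9=C10 of an acyclic triene ester.
3. C3–C4 comes from an alkenylzinc addition of a quaternary alkyne to an epoxy aldehyde. The oxirane is the first ring formed, by Sharpless epoxidation of a C9 dienol made from methallyl alcohol and prenyl bromide.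
4. The alkyne / masked aldehyde / allyl core comes from Eschenmoser–Tanabe unzipping of (R)-6-allyl-6-methylcyclohexenone oxide. C1, its methyl, C2, C3, C3', C2' and C1' are the seven carbons of o-cresol.
5. That enone comes from Birch dearomatisation of o-cresol TBS ether. This gives a tetrasubstituted silyl dienol ether, which is quaternised by Pd/PHOX allylation.

**Assumption and locants:** the C9=C10 geometry is read literally from the SMILES (ring carbons C8 and C11 cis, CH2OH trans to C11). C1 is the quaternary carbon, C2=C3 the E-alkene, C4 the ester carbinol, C5/C6 the epoxide, then C7, C8, C9 (bearing C12H2OH), C10 and C11. The side chain is C1'–C2'–C3'(OH)–isopropenyl.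

## Route

**Step 1**
Reactants: 1 o-cresol
Product: 2 tert-butyl(dimethyl)(2-methylphenoxy)silane
Conditions: TBSCl, imidazole, DMF, rt
Reagents that add atoms: tert-butyldimethylsilyl chloride CC(C)(C)[Si](C)(C)Cl
Why: This is a standard Corey silylation, and TBS is chosen because aryl TBS ethers survive dissolving-metal reduction.

**Step 2**
Reactants: 2 tert-butyl(dimethyl)(2-methylphenoxy)silane
Product: 3 tert-butyl(dimethyl)[(2-methylcyclohexa-1,4-dien-1-yl)oxy]silane
Conditions: Li, NH3(l), THF, t-BuOH, −78 to −33 °C; NH4Cl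
Reagents that add atoms: none
Why: In this Birch reduction both donor substituents (OSi, Me) stay on one retained double bond, so dearomatisation gives regiospecifically the tetrasubstituted silyl enol ether plus a skipped alkene that later becomes the enone, and no stereocentre is formed.

**Step 3**
Reactants: 3 tert-butyl(dimethyl)[(2-methylcyclohexa-1,4-dien-1-yl)oxy]silane; 4 diallyl carbonate
Product: 6 (6R)-6-allyl-6-methylcyclohex-2-en-1-one, via skipped enone 5 (not isolated)
Conditions: Pd2(dba)3 (2.5 mol %), (R)-t-Bu-PHOX (6 mol %), TBAT (35 mol %), THF, 25 °C; then DBU (0.2 equiv), 25 °C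
Reagents that add atoms: none
Why: In this Tsuji–Trost/Stoltz enantioselective allylic alkylation of a silyl enol ether, fluoride/allyloxide releases the enolate only at the methyl-bearing carbon, inner-sphere C–C coupling on the (R)-PHOX–Pd allyl sets C1 (about 88 % ee expected by analogy with 2-methylcyclohexanone), and DBU moves the skipped alkene into conjugation.

**Step 4**
Reactants: 6 (6R)-6-allyl-6-methylcyclohex-2-en-1-one
Product: 7 (3R)-3-allyl-3-methyl-7-oxabicyclo[4.1.0]heptan-2-one (epoxide epimers)
Conditions: 30 % H2O2, NaOH (cat.), MeOH, 0 °C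
Reagents that add atoms: hydrogen peroxide OO
Why: Weitz–Scheffer nucleophilic epoxidation attacks only the enone and not the allyl group, and the two new stereocentres are destroyed in the next step, so their ratio does not matter.

**Step 5**
Reactants: 7 (3R)-3-allyl-3-methyl-7-oxabicyclo[4.1.0]heptan-2-one
Product: 10 (4R)-4-ethynyl-7,7-dimethoxy-4-methylhept-1-ene, via epoxy sulfonylhydrazone 8 (not isolated), via alkynal 9 (not isolated)
Conditions: 2,4-(O2N)2C6H3SO2NHNH2, THF, −10 °C, then pyridine, 0 °C to rt; crude aldehyde + HC(OMe)3, MeOH, PPTS (cat.), rt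
Reagents that add atoms: trimethyl orthoformate COC(OC)OC
Why: Eschenmoser–Tanabe fragmentation (dinitrobenzenesulfonylhydrazide variant for aldehyde-forming cases) cleaves C3–C3', turns C2/C3 into the terminal alkyne and C3' into the aldehyde without touching C1, and acetalisation masks the aldehyde for the hydrometalation.

**Step 6**
Reactants: 11 2-methylprop-2-en-1-ol; 12 1-bromo-3-methylbut-2-ene
Product: 14 6-methyl-2-methylidenehept-5-en-1-ol, via dilithio methallyl alkoxide 13 (not isolated)
Conditions: n-BuLi (2.2 equiv), TMEDA, Et2O, 0 °C to rt; then 12, −78 °C to rt; H2O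
Reagents that add atoms: none
Why: This is an allylic dianion alkylation in which the C-lithiated methallyl alkoxide displaces the primary allylic bromide by SN2 and forms C7–C8 in one step.

**Step 7**
Reactants: 14 6-methyl-2-methylidenehept-5-en-1-ol
Product: 15 tert-butyl(dimethyl)[(6-methyl-2-methylidenehept-5-en-1-yl)oxy]silane
Conditions: TBSCl, imidazole, CH2Cl2, rt
Reagents that add atoms: tert-butyldimethylsilyl chloride CC(C)(C)[Si](C)(C)Cl
Why: Standard silylation removes the directing ability of the C12 hydroxyl before the Sharpless step and protects it through the later acylation.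

**Step 8**
Reactants: 15 tert-butyl(dimethyl)[(6-methyl-2-methylidenehept-5-en-1-yl)oxy]silane
Product: 16 (2E)-6-{[tert-butyl(dimethyl)silyl]oxymethyl}-2-methylhepta-2,6-dien-1-ol
Conditions: SeO2 (0.3 equiv), t-BuOOH, CH2Cl2, 0 °C
Reagents that add atoms: tert-butyl hydroperoxide CC(C)(C)OO
Why: In this Sharpless–Umbreit catalytic SeO2 allylic oxidation, the ene/[2,3] sequence reacts fastest at the trisubstituted alkene and oxidises only the E-methyl group, which fixes the C5=C6 geometry.

**Step 9**
Reactants: 16 (2E)-6-{[tert-butyl(dimethyl)silyl]oxymethyl}-2-methylhepta-2,6-dien-1-ol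
Product: 17 [(2R,3R)-3-(3-{[tert-butyl(dimethyl)silyl]oxymethyl}but-3-en-1-yl)-2-methyloxiran-2-yl]methanol
Conditions: Ti(Oi-Pr)4 (10 mol %), D-(−)-DET (12 mol %), t-BuOOH, 4 Å MS, CH2Cl2, −20 °C
Reagents that add atoms: tert-butyl hydroperoxide CC(C)(C)OO
Why: In this Sharpless asymmetric epoxidation, D-(−)-tartrate delivers oxygen to the face that gives the (2R,3R)-epoxy alcohol from an (E)-2-methylallylic alcohol, which sets C5 and C6 (over 95 % ee) and leaves the non-directed 1,1-disubstituted alkene alone.

**Step 10**
Reactants: 17 [(2R,3R)-3-(3-{[tert-butyl(dimethyl)silyl]oxymethyl}but-3-en-1-yl)-2-methyloxiran-2-yl]methanol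
Product: 18 (2S,3R)-3-(3-{[tert-butyl(dimethyl)silyl]oxymethyl}but-3-en-1-yl)-2-methyloxirane-2-carbaldehyde
Conditions: TEMPO (10 mol %), PhI(OAc)2, CH2Cl2, rt
Reagents that add atoms: none
Why: TEMPO/BAIB (Piancatelli–Margarita) oxidation stops at the aldehyde under near-neutral conditions, and the α-carbon is fully substituted, so it cannot epimerise.

**Step 11**
Reactants: 10 (4R)-4-ethynyl-7,7-dimethoxy-4-methylhept-1-ene; 18 (2S,3R)-epoxy aldehyde
Product: 21 (1S,2E,4R)-1-[(2R,3R)-3-(3-{[tert-butyl(dimethyl)silyl]oxymethyl}but-3-en-1-yl)-2-methyloxiran-2-yl]-4-(3,3-dimethoxypropyl)-4-methylhepta-2,6-dien-1-ol, via alkenylzirconocene 19 (not isolated), via alkenylzinc 20 (not isolated)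
Conditions: Cp2ZrHCl (1.05 equiv), CH2Cl2, rt; toluene, Me2Zn, −65 °C; (−)-MIB (10 mol %), 18, −30 to 0 °C; aq NH4Cl
Reagents that add atoms: none
Why: In this Wipf hydrozirconation–zinc transmetalation with amino-alcohol-catalysed (Noyori/Oppolzer type) alkenylzinc addition, syn-hydrozirconation of the terminal alkyne (faster than the allyl group) fixes E-C2=C3, (−)-MIB gives the 4S (syn) carbinol, and the minor C1 enantiomer becomes a separable diastereomer here.

**Step 12**
Reactants: 21 coupled (4S)-allylic alcohol; 22 3-methylbut-2-enoic acid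
Product: 23 3-methylbut-2-enoate ester of 21
Conditions: DCC, DMAP (cat.), CH2Cl2, 0 °C to rt
Reagents that add atoms: none
Why: Steglich esterification acylates the only free hydroxyl with retention at C4 and avoids the amine/acid chloride conditions that deconjugate senecioyl units.

**Step 13**
Reactants: 23 3-methylbut-2-enoate ester of 21
Product: 24 macrocycle: the target ring system carrying C12–OTBS and a 3,3-dimethoxypropyl chain on C1
Conditions: Hoveyda–Grubbs II (15 mol %), 1,4-benzoquinone (20 mol %), toluene (0.5 mM), 80 °C, Ar sparge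
Reagents that add atoms: none
Why: In this ring-closing metathesis the catalyst loads on the allyl group and closes on the 1,1-disubstituted alkene (the isopropenyl group is still absent, so no seven-membered ring can form), and placing the bulky CH2OTBS cis to H rather than cis to the neopentyl C11 favours the required ring-cis trisubstituted alkene.

**Step 14**
Reactants: 24 macrocyclic acetal
Product: 25 macrocyclic aldehyde (3-oxopropyl chain on C1, C12–OTBS)
Conditions: PPTS (0.2 equiv), acetone/H2O 10:1, 45 °C
Reagents that add atoms: water O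
Why: Mild acid-catalysed acetal hydrolysis cleaves an unhindered aliphatic dimethyl acetal well before the epoxide (deactivated by the adjacent acyloxy carbon) or the TBS ether.

**Step 15**
Reactants: 25 macrocyclic aldehyde; 26 isopropenylmagnesium bromide
Product: 28 C12-O-TBS ether of the target, via diisopropenylzinc 27 (not isolated)
Conditions: 26 (4 equiv), ZnCl2 (2 equiv), Et2O, then 1,4-dioxane, filter; (−)-MIB (10 mol %), toluene, 25, 0 °C; aq NH4Cl
Reagents that add atoms: none
Why: In this catalytic asymmetric alkenylzinc addition (Oppolzer/Nugent type), (−)-MIB directs attack to the same aldehyde face as in step 11, which here is labelled 3'R because the nucleophile outranks the alkyl chain, and the ester and epoxide are inert to diorganozincs.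

**Step 16**
Reactants: 28 C12-O-TBS ether of the target
Product: 29 target CNP0309478.1
Conditions: TBAF, AcOH (1:1), THF, 0 °C to rt
Reagents that add atoms: none
Why: Buffered fluoride desilylation removes the primary allylic TBS group without acyl migration or epoxide opening and touches no stereocentre.

## Compound list

1 | o-cresol | Cc1ccccc1O | starting material
2 | tert-butyl(dimethyl)(2-methylphenoxy)silane | Cc1ccccc1O[Si](C)(C)C(C)(C)C | intermediate
3 | tert-butyl(dimethyl)[(2-methylcyclohexa-1,4-dien-1-yl)oxy]silane | CC1=C(O[Si](C)(C)C(C)(C)C)CC=CC1 | intermediate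
4 | diallyl carbonate | C=CCOC(=O)OCC=C | starting material
5 | (2S)-2-allyl-2-methylcyclohex-4-en-1-one (not isolated) | C=CC[C@@]1(C)CC=CCC1=O | intermediate
6 | (6R)-6-allyl-6-methylcyclohex-2-en-1-one | C=CC[C@@]1(C)CCC=CC1=O | intermediate
7 | (3R)-3-allyl-3-methyl-7-oxabicyclo[4.1.0]heptan-2-one, epoxide epimers | C=CC[C@@]1(C)CCC2OC2C1=O | intermediate
8 | 2,4-dinitrobenzenesulfonylhydrazone of 7 (not isolated) | C=CC[C@@]1(C)CCC2OC2C1=NNS(=O)(=O)c1ccc([N+](=O)[O-])cc1[N+](=O)[O-] | intermediate
9 | (4R)-4-ethynyl-4-methylhept-6-enal (not isolated) | O=CCC[C@@](CC=C)(C)C#C | intermediate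
10 | (4R)-4-ethynyl-7,7-dimethoxy-4-methylhept-1-ene | COC(OC)CC[C@@](CC=C)(C)C#C | intermediate
11 | 2-methylprop-2-en-1-ol | C=C(C)CO | starting material
12 | 1-bromo-3-methylbut-2-ene | CC(C)=CCBr | starting material
13 | dilithio methallyl alkoxide (not isolated) | [Li]CC(=C)CO[Li] | intermediate
14 | 6-methyl-2-methylidenehept-5-en-1-ol | C=C(CO)CCC=C(C)C | intermediate
15 | TBS ether of 14 | C=C(CO[Si](C)(C)C(C)(C)C)CCC=C(C)C | intermediate
16 | (2E)-6-(TBSO-methyl)-2-methylhepta-2,6-dien-1-ol | C=C(CO[Si](C)(C)C(C)(C)C)CC/C=C(\C)CO | intermediate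
17 | (2R,3R)-epoxy alcohol | OC[C@@]1(C)O[C@@H]1CCC(=C)CO[Si](C)(C)C(C)(C)C | intermediate
18 | (2S,3R)-epoxy aldehyde | O=C[C@@]1(C)O[C@@H]1CCC(=C)CO[Si](C)(C)C(C)(C)C | intermediate
19 | (E)-alkenyl(chloro)zirconocene from 10 (not isolated) | COC(OC)CC[C@@](CC=C)(C)/C=C/[Zr](Cl)(C1C=CC=C1)C1C=CC=C1 | intermediate
20 | (E)-alkenyl(methyl)zinc from 19 (not isolated) | COC(OC)CC[C@@](CC=C)(C)/C=C/[Zn]C | intermediate
21 | coupled (4S)-allylic alcohol | COC(OC)CC[C@@](CC=C)(C)/C=C/[C@H](O)[C@@]1(C)O[C@@H]1CCC(=C)CO[Si](C)(C)C(C)(C)C | intermediate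
22 | 3-methylbut-2-enoic acid | CC(C)=CC(=O)O | starting material
23 | senecioate ester of 21 | COC(OC)CC[C@@](CC=C)(C)/C=C/[C@H](OC(=O)C=C(C)C)[C@@]1(C)O[C@@H]1CCC(=C)CO[Si](C)(C)C(C)(C)C | intermediate
24 | macrocyclic acetal, C12–OTBS | COC(OC)CC[C@@]1(C)/C=C/[C@H](OC(=O)C=C(C)C)[C@@]2(C)O[C@@H]2CC/C(CO[Si](C)(C)C(C)(C)C)=C\C1 | intermediate
25 | macrocyclic aldehyde, C12–OTBS | O=CCC[C@@]1(C)/C=C/[C@H](OC(=O)C=C(C)C)[C@@]2(C)O[C@@H]2CC/C(CO[Si](C)(C)C(C)(C)C)=C\C1 | intermediate
26 | isopropenylmagnesium bromide | C=C(C)[Mg]Br | starting material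
27 | diisopropenylzinc (not isolated) | C=C(C)[Zn]C(C)=C | intermediate
28 | C12-O-TBS ether of the target | C=C(C)[C@H](O)CC[C@@]1(C)/C=C/[C@H](OC(=O)C=C(C)C)[C@@]2(C)O[C@@H]2CC/C(CO[Si](C)(C)C(C)(C)C)=C\C1 | intermediate
29 | CNP0309478.1 | C=C(C)[C@H](O)CC[C@@]1(C)/C=C/[C@H](OC(=O)C=C(C)C)[C@@]2(C)O[C@@H]2CC/C(CO)=C\C1 | target

## Step count

Total steps: 16. The longest linear sequence is 11 steps (steps 1–5, then 11–16). Steps 6–10 form the second branch.

## Steps most likely to fail

**Step 13.** Closing an 11-membered ring with a trisubstituted alkene may give oligomers or the ring-trans isomer, because the size difference between CH2OTBS and the ring CH2 is small.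

The fallback sets out from 23 and closes the ring on an electron-poor alkene whose geometry is thermodynamically biased and can be equilibrated.
- Buffered TBAF gives the free allylic alcohol F6.
- MnO2 gives the 2-substituted acrolein F7.
- Metathesis gives the macrocyclic enal F8, in which CHO trans to C11 is the stable arrangement. A wrong isomer can be equilibrated by reversible thiol or amine conjugate addition.
- Luche reduction gives the macrocyclic allylic alcohol F9.
- PPTS hydrolysis gives the hydroxy aldehyde F10.
- The (−)-MIB/diisopropenylzinc addition, with one extra equivalent for the free hydroxyl, comes back to the route at 29.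

**Step 3.** The liberated 1,4-dihydrocresolate can rearomatise by β-hydride loss on palladium. In addition, skipped enone 5 is acidic enough to be allylated a second time.

The fallback sets out from 1 and separates dearomatisation from the unsaturation.
- Selective Pd/C hydrogenation gives 2-methylcyclohexanone F1.
- Thermodynamic enolisation and O-acylation with allyl chloroformate gives allyl 2-methylcyclohex-1-en-1-yl carbonate F2.
- Decarboxylative Pd/(R)-t-Bu-PHOX allylation gives (R)-2-allyl-2-methylcyclohexanone F3.
- IBX dehydrogenation, which is possible only on the CH2 side, comes back to the route at 6.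

**Step 11.** Ligand control in the presence of zirconocene by-products, and the intrinsic facial bias of an α-methyl epoxy aldehyde, may give poor selectivity at C4.

The fallback sets out from 21, taken as the C4 epimer mixture, and installs the ester with inversion instead of retention.
- Dess–Martin oxidation gives the epoxy enone F4.
- Chelation-controlled Zn(BH4)2 reduction gives the anti (4R)-alcohol F5.
- Mitsunobu esterification with 22 (PPh3, DIAD) inverts C4 and comes back to the route at 23.

## Further compounds

F1 | step 3 | 2-methylcyclohexanone | CC1CCCCC1=O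
F2 | step 3 | allyl 2-methylcyclohex-1-en-1-yl carbonate | C=CCOC(=O)OC1=C(C)CCCC1
F3 | step 3 | (R)-2-allyl-2-methylcyclohexanone | C=CC[C@@]1(C)CCCCC1=O
F4 | step 11 | epoxy enone (C4 ketone of 21) | COC(OC)CC[C@@](CC=C)(C)/C=C/C(=O)[C@@]1(C)O[C@@H]1CCC(=C)CO[Si](C)(C)C(C)(C)C
F5 | step 11 | (4R)-epimer of 21 | COC(OC)CC[C@@](CC=C)(C)/C=C/[C@@H](O)[C@@]1(C)O[C@@H]1CCC(=C)CO[Si](C)(C)C(C)(C)C
F6 | step 13 | desilylated 23 (free C12 alcohol) | COC(OC)CC[C@@](CC=C)(C)/C=C/[C@H](OC(=O)C=C(C)C)[C@@]1(C)O[C@@H]1CCC(=C)CO
F7 | step 13 | 2-substituted acrolein from F6 | COC(OC)CC[C@@](CC=C)(C)/C=C/[C@H](OC(=O)C=C(C)C)[C@@]1(C)O[C@@H]1CCC(=C)C=O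
F8 | step 13 | macrocyclic enal | COC(OC)CC[C@@]1(C)/C=C/[C@H](OC(=O)C=C(C)C)[C@@]2(C)O[C@@H]2CC/C(C=O)=C\C1
F9 | step 13 | macrocyclic allylic alcohol acetal | COC(OC)CC[C@@]1(C)/C=C/[C@H](OC(=O)C=C(C)C)[C@@]2(C)O[C@@H]2CC/C(CO)=C\C1
F10 | step 13 | macrocyclic hydroxy aldehyde | O=CCC[C@@]1(C)/C=C/[C@H](OC(=O)C=C(C)C)[C@@]2(C)O[C@@H]2CC/C(CO)=C\C1
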